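# Synthesis plan for (1S,2R,3E,7S,8R,11S,12Z)-7-acetoxy-8,11-epidioxycembra-3,12,15(17)-trien-16,2-olide (30)

Cembrane numbering is used for all intermediates. C1 is the ring CH next to the lactone, C2 the lactone O–CH, C16 the lactone C=O, C17 the exocyclic CH2, and C18, C19, C20 the methyl groups on C4, C8, C12. Compound numbers are those of the steps and of the compound list.

## The problem

Target 30 is a 14-membered carbocycle (C1–C14) that carries a trans-fused α-methylene-γ-butyrolactone on C1/C2 and is bridged from C8 to C11 by a peroxide, so that the two oxygens with C8, C9, C10 and C11 form a 1,2-dioxane inside the large ring. Its five stereocentres fall into two groups, C1/C2 at the lactone and C7/C8/C11 around the dioxane, which are separated by two trisubstituted alkenes and cannot direct one another; each group must be secured in absolute form before the halves are joined. Within the groups control is available: C2 can steer a substituent onto C1 from the opposite face, the C–O bonds at C8 and C11 must be cis, and the quaternary C8 can bias additions to a carbonyl at C7. The two ring alkenes have opposite geometry (3E, 12Z), and neither should be left to a ring closure whose selectivity cannot be foreseen. The peroxide excludes low-valent metals, aluminium hydrides and catalytic hydrogenation. The hydrogen at C11 is allylic and peroxidic and is removed by bases with cleavage of the O–O bond (Kornblum–DeLaMare). The exocyclic methylene lactone is a Michael acceptor, the lactone C2–O bond is allylic, and the C7 acetate is enolisable. A short entry is possible because C7–C12 with the methyl groups C19 and C20 are the eight carbons of m-xylene, with dioxygen laid across the para-related C8 and C11. A dearomatised m-xylene can take up O2 in one cycloaddition, and the ring alkene that remains (C7=C12) marks the bond to be cut later to release the two arms.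

## Retrosynthesis

**C7–O acyl bond and C15=C17 (30 ⇒ 29 ⇒ 28 ⇒ 25).** The acetate is removed first to alcohol 29, which is kept as silyl ether 28, and the exocyclic methylene is then cut back to the saturated lactone 25 (through Mannich base 26 and its methiodide 27). A methylene lactone carried from earlier would add ylides, be reduced in the hydrogen-transfer step and offer metathesis a further alkene. The price is that 25 must be enolised with an amide base. That forbids an acetate at C7 at that stage and asks the O–O and C11–H bonds to survive the base at low temperature.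

**C5–C6 (25 ⇒ 24 ⇒ 23).** The large ring is opened at a bond that is saturated in the target. Closing at C3=C4 or C12=C13 by metathesis would leave a trisubstituted geometry to chance. A diene–ene metathesis that forms C5=C6 in 24 has no such issue, because that alkene is then saturated and its geometry is irrelevant. The precursor 23 is acyclic. The forward steps must close at the terminal alkene of a 1,3-diene and then saturate one disubstituted alkene beside two trisubstituted ones without touching the peroxide.

**C12=C13 (23 ⇒ 10 + 21).** Cutting the Z alkene gives methyl ketone 10 and phosphonium salt 21 (ylide 22). A ketone flanked by an oxygen-bearing carbon is the substrate class for which non-stabilised ylides give Z-trisubstituted alkenes. Cuts at C13–C14 or C1–C14 would need copper or palladium reagents in the presence of the peroxide. The cut divides the molecule into a ten-carbon and an eleven-carbon half, each holding one group of stereocentres. The forward reaction must outrun proton abstraction at C11.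

**C6–C7 and the resolution (10 ⇒ 9 ⇒ 8 ⇒ 7).** Removal of the silyl group and of the vinyl group leads to keto aldehyde 7. A vinyl nucleophile is chosen over a longer chain because it supplies the metathesis partner and turns C7 into a secondary allylic alcohol, the best-understood substrate for a kinetic resolution. The racemate 8 is therefore resolved to 9 at this point, and not at the stage of the bicyclic peroxide. The addition must discriminate aldehyde from ketone and set C7 relative to C8.

**C7=C12 (7 ⇒ 5).** Reconnecting the two carbonyl carbons gives bicyclic alkene 5 (ozonide 6 lies on the forward path). The cis relationship of the two arms in 7 is then a consequence of the bicycle and needs no control.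

**O–C8 and O–C11 (5 ⇒ 3 + 4).** Both C–O bonds are cut at once to the cyclic diene 3 and dioxygen 4. This removes the dioxane ring and both of its stereocentres and leaves an achiral hydrocarbon. The forward cycloaddition must win over ene reactions at the allylic positions.

**Dearomatisation (3 ⇒ 2 ⇒ 1).** Diene 3 is the conjugated isomer of the Birch product 2 of m-xylene 1.

**Lactone half, alkenes (21 ⇒ 20 ⇒ 19 ⇒ 17).** The phosphonium group comes from a primary iodide, the diene terminus from enal 19 by methylenation, and the E C3=C4 bond from an aldehyde (18, not isolated) and a formyl-stabilised ylide. A stabilised ylide is the most reliable way to an E-trisubstituted alkene, and an aldehyde terminus is preferred to an ester because the lactone would not survive an ester reduction.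

**Lactone half, stereocentres (17 ⇒ 16 ⇒ 15 ⇒ 13 ⇒ 12 ⇒ 11).** The two-carbon arm on C1 is traced through iodide 16, alcohol 15 and borane 14 to a vinyl group. The C1–C14 bond is cut to butenolide 12, the silyl ether of the chiral-pool alcohol 11. The existing C2 centre of 11 directs the conjugate addition to the opposite face and so supplies C1.

## Roads not taken

**Alternative 1:** The cut is C2–C3. A seco aldehyde bearing an E-alkenyl iodide at C3 would be closed with CrCl2 and catalytic NiCl2 to the 14-membered allylic alcohol A1; the open-chain substrate is A2.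
- Merits: the closure is convergent, fixes the C3=C4 geometry in the iodide, and belongs to the most dependable macrocyclisations of cembranoids. In skeleton assembly this road is better than the chosen one, since it needs neither a metathesis nor a reduction.
- Weak points: A1 has a C11 ketone and a C7=C8 alkene but no peroxide, and divalent chromium would not tolerate one. C7, C8, C11 and the O–O bridge would all have to be made afterwards on a flexible macrocycle with two further trisubstituted alkenes. The carbinol C2 is set only by induction from C1, and the lactone must still be oxidised up from a silyl-protected allylic alcohol.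
- Comparison: the chosen plan sets against this closure three dioxane-region stereocentres fixed in a rigid bicycle and by a reagent-controlled resolution before any large ring exists. It pays with ten steps in which a peroxide restricts the choice of reagents.

**Alternative 2:** The cut is O–C11 together with C11–H. The 7-O-deacetyl compound A3, identical with 29, would come from hydroperoxy ketone A4, which closes to a cyclic peroxyhemiketal that Me3SiOTf and Et3SiH reduce through the peroxycarbenium ion.
- Merits: the peroxide appears one step before the end, so nothing before it is peroxide-limited, and both hemiketal epimers converge on one cation. In these respects it is better than the chosen plan, with which it shares the last step.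
- Weak points: in A4 the C11 carbonyl is conjugated with C12=C13, so the cation is an allyl cation open to hydride at C13 and to loss of the Z geometry. The tertiary hydroperoxide at C8 must be installed with defined configuration next to C7 on a macrocycle. The cis outcome rests on the facial preference of hydride delivery to a ring-embedded cation. The allylic lactone C–O bond must survive a strong Lewis acid.
- Comparison: the chosen plan offers a dioxane whose cis geometry follows from the cycloaddition itself, and C8 is made with its oxygen in place.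

**Alternative 3:** The cut is C9–C10. The trienone lactone A5 would arise from the 14-membered β-keto lactone A6 when Pd(PPh3)4 ionises the C7 allylic ester, CO2 is lost and the C10 enolate attacks C9.
- Merits: a macrolactonisation replaces a carbocyclisation, CO2 is the only by-product and the allyl unit delivers the E C7=C8 alkene. As a solution to the carbocycle it is the most inventive of the three.
- Weak points: the enolate can attack either allyl terminus (C7 gives a 12-membered ring) or react through oxygen. Zerovalent palladium can also ionise the allylic C2–O bond of the butyrolactone. A5 still lacks the C7 oxygen, the C8–O bond and the peroxide, so the oxygenation problems of Alternatives 1 and 2 remain.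
- Comparison: the chosen plan solves the peroxide first and makes the ring with a catalyst that tolerates it.

Key step: step 3

Remarks: Compounds 5–8 are racemates; their SMILES show the enantiomer that is carried on, and absolute configuration enters in step 6. The geometry of the C5=C6 alkene formed in step 17 is immaterial because step 18 saturates it; 24 is drawn as the 5E isomer. Peroxides 5–7 are small and should be handled in solution.

## Route

Step 1
Reactants: 1 m-xylene
Product: 2 1,5-dimethylcyclohexa-1,4-diene
Conditions: Li, NH3(l), EtOH, THF, −78 to −33 °C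
Reagents that add atoms: none
Why: Birch reduction; the alkyl groups stay on the surviving alkene carbons, so m-xylene gives the 1,5-dimethyl-1,4-diene.

Step 2
Reactants: 2 1,5-dimethylcyclohexa-1,4-diene
Product: 3 1,3-dimethylcyclohexa-1,3-diene
Conditions: KOtBu (0.2 equiv), DMSO, 25 °C
Reagents that add atoms: none
Why: Base-mediated prototropic isomerisation of a skipped to a conjugated diene through the pentadienyl anion; 3 is the only conjugated isomer with both methyl groups on the diene and should be the main component at equilibrium, while residual 2, minor isomers and any m-xylene are removed after step 3.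

Step 3
Reactants: 3 1,3-dimethylcyclohexa-1,3-diene; 4 dioxygen
Product: 5 rac-(1R,4S)-1,5-dimethyl-2,3-dioxabicyclo[2.2.2]oct-5-ene
Conditions: O2, tetraphenylporphyrin (0.1 mol%), visible light, CH2Cl2, −30 °C
Reagents that add atoms: none
Why: Energy transfer from the excited dye gives singlet dioxygen, which adds as the two-atom component across the termini of the ring-locked s-cis diene in a concerted suprafacial (4+2) cycloaddition. The closest known reaction type is the sensitised photooxygenation of cyclohexa-1,3-dienes to 2,3-dioxabicyclo[2.2.2]oct-5-enes, as in the conversion of α-terpinene into ascaridole. The 1,2-dioxane closes in the (4+2) mode, with both C–O bonds (the future O–C8 and O–C11) formed on one face in one event. The two new stereocentres, C8 and C11, are controlled relative to each other by the suprafacial addition and the bicyclic frame, so only the cis bridge can form. Their absolute configuration is not controlled because the two faces of achiral 3 are enantiotopic; 5 is a racemate and is resolved in step 6. The step needs cycloaddition to win over ene hydroperoxidation at the two methyl groups and the ring CH2 groups; the enforced s-cis geometry and the electron-rich, doubly trisubstituted diene secure this, helped by the low temperature. Regiochemistry is not an issue, since 3 has one diene and the unsymmetrical product is the one required, with the methyl-bearing alkene carbon next to the CH bridgehead. Endoperoxides from minor diene isomers are separated by chromatography.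

Step 4
Reactants: 5 rac-(1R,4S)-1,5-dimethyl-2,3-dioxabicyclo[2.2.2]oct-5-ene
Product: 7 rac-(3R,6S)-6-acetyl-3-methyl-1,2-dioxane-3-carbaldehyde, via ozonide 6 (not isolated)
Conditions: O3, CH2Cl2, −78 °C; then Me2S, −78 to 20 °C
Reagents that add atoms: ozone, [O-][O+]=O
Why: Ozonolysis with reductive work-up; the only alkene is cleaved to the C7 aldehyde and C12 methyl ketone, and dimethyl sulfide reduces the ozonide but not a dialkyl peroxide. C8 and C11 are untouched, so the arms stay cis; no base is used because the C11–H next to the new ketone is prone to Kornblum–DeLaMare cleavage.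

Step 5
Reactants: 7 rac-(3R,6S)-6-acetyl-3-methyl-1,2-dioxane-3-carbaldehyde
Product: 8 rac-1-[(3S,6R)-6-[(1S)-1-hydroxyprop-2-en-1-yl]-6-methyl-1,2-dioxan-3-yl]ethan-1-one
Conditions: CH2=CHMgBr, ClTi(OiPr)3, THF, −78 °C; then 7, −78 to −30 °C
Reagents that add atoms: vinylmagnesium bromide, C=C[Mg]Br
Why: Carbonyl addition of an organotitanium reagent (CH2=CHTi(OiPr)3, formed in the flask), which attacks aldehydes much faster than ketones, is weakly basic and does not chelate. The polar Felkin–Anh mode should therefore operate, with vinyl entering anti to the C8–O bond and past the C19 methyl, not the ring CH2, which gives the 7S relative to 8R relationship.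

Step 6
Reactants: 8 rac-1-[(3S,6R)-6-[(1S)-1-hydroxyprop-2-en-1-yl]-6-methyl-1,2-dioxan-3-yl]ethan-1-one
Product: 9 1-[(3S,6R)-6-[(1S)-1-hydroxyprop-2-en-1-yl]-6-methyl-1,2-dioxan-3-yl]ethan-1-one
Conditions: Ti(OiPr)4, L-(+)-diisopropyl tartrate, t-BuOOH (0.6 equiv), 4 Å molecular sieves, CH2Cl2, −20 °C
Reagents that add atoms: none
Why: Sharpless kinetic resolution of a secondary allylic alcohol; the L-(+)-tartrate catalyst epoxidises the 7R enantiomer (the spatial counterpart of the fast-reacting S enantiomers of simple carbinols, the descriptor changing because C8 outranks vinyl) and leaves the 7S alcohol. Because step 5 tied C7 to C8 and C11, this also fixes the absolute configuration of the dioxane.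

Step 7
Reactants: 9 1-[(3S,6R)-6-[(1S)-1-hydroxyprop-2-en-1-yl]-6-methyl-1,2-dioxan-3-yl]ethan-1-one
Product: 10 1-[(3S,6R)-6-[(1S)-1-(tert-butyldimethylsilyloxy)prop-2-en-1-yl]-6-methyl-1,2-dioxan-3-yl]ethan-1-one
Conditions: TBSOTf, 2,6-lutidine, CH2Cl2, −78 to −40 °C
Reagents that add atoms: tert-butyldimethylsilyl trifluoromethanesulfonate, CC(C)(C)[Si](C)(C)OS(=O)(=O)C(F)(F)F
Why: Silylation of a hindered secondary alcohol with a silyl triflate; the hindered weak base and low temperature spare the C11–H next to the ketone.

Step 8
Reactants: 11 (S)-5-(hydroxymethyl)furan-2(5H)-one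
Product: 12 (S)-5-[(tert-butyldimethylsilyloxy)methyl]furan-2(5H)-one
Conditions: TBSCl, imidazole, CH2Cl2, 0 to 20 °C
Reagents that add atoms: tert-butyldimethylsilyl chloride, CC(C)(C)[Si](C)(C)Cl
Why: Silylation of a primary alcohol; the free hydroxyl would quench the cuprate of step 9, and the bulky ether strengthens the facial bias.

Step 9
Reactants: 12 (S)-5-[(tert-butyldimethylsilyloxy)methyl]furan-2(5H)-one
Product: 13 (4R,5S)-5-[(tert-butyldimethylsilyloxy)methyl]-4-ethenyloxolan-2-one
Conditions: (CH2=CH)2CuMgBr [from CH2=CHMgBr (2 equiv) and CuBr·SMe2 (1 equiv)], THF, −78 °C; aq NH4Cl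
Reagents that add atoms: vinylmagnesium bromide, C=C[Mg]Br
Why: Conjugate addition of a vinyl cuprate to a butenolide; the silyloxymethyl group on C2 blocks one face, so vinyl enters anti and sets C1 trans to C2 as in the target.

Step 10
Reactants: 13 (4R,5S)-5-[(tert-butyldimethylsilyloxy)methyl]-4-ethenyloxolan-2-one
Product: 15 (4S,5S)-5-[(tert-butyldimethylsilyloxy)methyl]-4-(2-hydroxyethyl)oxolan-2-one, via alkylborane 14 (not isolated)
Conditions: 9-BBN, THF, 0 to 20 °C; then NaBO3·4H2O, H2O, 20 °C
Reagents that add atoms: 9-borabicyclo[3.3.1]nonane, B1C2CCCC1CCC2 (its atoms are carried only in 14); sodium perborate tetrahydrate, [Na+].[Na+].O[B-]1(O)OO[B-](O)(O)OO1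
Why: Anti-Markovnikov hydroboration–oxidation of a terminal alkene; 9-BBN does not reduce the lactone, and perborate oxidises the C–B bond without the strongly basic medium that would open it.

Step 11
Reactants: 15 (4S,5S)-5-[(tert-butyldimethylsilyloxy)methyl]-4-(2-hydroxyethyl)oxolan-2-one
Product: 16 (4R,5S)-5-[(tert-butyldimethylsilyloxy)methyl]-4-(2-iodoethyl)oxolan-2-one
Conditions: I2, PPh3, imidazole, CH2Cl2, 0 °C
Reagents that add atoms: iodine, II
Why: Appel-type iodination of a primary alcohol through the alkoxyphosphonium ion; the silyl ether and lactone are inert.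

Step 12
Reactants: 16 (4R,5S)-5-[(tert-butyldimethylsilyloxy)methyl]-4-(2-iodoethyl)oxolan-2-one
Product: 17 (4R,5S)-5-(hydroxymethyl)-4-(2-iodoethyl)oxolan-2-one
Conditions: HF·pyridine, THF, 0 to 20 °C
Reagents that add atoms: none
Why: Fluoride cleavage of a primary silyl ether under mildly acidic conditions that leave the lactone and the primary iodide alone.

Step 13
Reactants: 17 (4R,5S)-5-(hydroxymethyl)-4-(2-iodoethyl)oxolan-2-one
Product: 19 (2E)-3-[(2S,3R)-3-(2-iodoethyl)-5-oxooxolan-2-yl]-2-methylprop-2-enal, via aldehyde 18 (not isolated)
Conditions: Dess–Martin periodinane, NaHCO3, CH2Cl2, 0 to 20 °C; then Ph3P=C(CH3)CHO, 20 to 40 °C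
Reagents that add atoms: 2-(triphenylphosphoranylidene)propanal, CC(C=O)=P(c1ccccc1)(c1ccccc1)c1ccccc1
Why: Alcohol oxidation followed in the same flask by Wittig olefination with a stabilised ylide, which gives the E C3=C4 alkene. Trapping in situ avoids isolating the epimerisable α-acyloxy aldehyde 18, and the ylide reacts only once because enal 19 is much less electrophilic.

Step 14
Reactants: 19 (2E)-3-[(2S,3R)-3-(2-iodoethyl)-5-oxooxolan-2-yl]-2-methylprop-2-enal
Product: 20 (4R,5S)-4-(2-iodoethyl)-5-[(1E)-2-methylbuta-1,3-dien-1-yl]oxolan-2-one
Conditions: Ph3PCH3Br, KN(SiMe3)2, THF, 0 °C; then 19, −78 to 0 °C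
Reagents that add atoms: methyltriphenylphosphonium bromide, C[P+](c1ccccc1)(c1ccccc1)c1ccccc1.[Br-]
Why: Wittig methylenation of an enal; at −78 °C carbonyl addition outruns substitution at the primary iodide and attack on the lactone, and the C3=C4 geometry is untouched.

Step 15
Reactants: 20 (4R,5S)-4-(2-iodoethyl)-5-[(1E)-2-methylbuta-1,3-dien-1-yl]oxolan-2-one
Product: 21 {2-[(2S,3R)-2-[(1E)-2-methylbuta-1,3-dien-1-yl]-5-oxooxolan-3-yl]ethyl}triphenylphosphonium iodide
Conditions: PPh3, MeCN, 80 °C
Reagents that add atoms: triphenylphosphine, c1ccc(cc1)P(c1ccccc1)c1ccccc1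
Why: SN2 quaternisation of a primary iodide by a phosphine.

Step 16
Reactants: 21 {2-[(2S,3R)-2-[(1E)-2-methylbuta-1,3-dien-1-yl]-5-oxooxolan-3-yl]ethyl}triphenylphosphonium iodide; 10 1-[(3S,6R)-6-[(1S)-1-(tert-butyldimethylsilyloxy)prop-2-en-1-yl]-6-methyl-1,2-dioxan-3-yl]ethan-1-one
Product: 23 (4S,5S)-4-[(2Z)-3-{(3S,6R)-6-[(1S)-1-(tert-butyldimethylsilyloxy)prop-2-en-1-yl]-6-methyl-1,2-dioxan-3-yl}but-2-en-1-yl]-5-[(1E)-2-methylbuta-1,3-dien-1-yl]oxolan-2-one, via ylide 22 (not isolated)
Conditions: 21, NaN(SiMe3)2, THF, −78 °C; then 10, −78 to 0 °C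
Reagents that add atoms: none
Why: Wittig olefination of an α-oxygenated methyl ketone with a non-stabilised ylide, the reaction known to give Z-trisubstituted allylic ethers, so the oxygen-bearing C11 ends cis to the ylide chain (C14). The phosphonium CH2 is more acidic than the lactone CH2, and addition to the activated ketone at −78 °C should be faster than proton abstraction at C11.

Step 17
Reactants: 23 (4S,5S)-4-[(2Z)-3-{(3S,6R)-6-[(1S)-1-(tert-butyldimethylsilyloxy)prop-2-en-1-yl]-6-methyl-1,2-dioxan-3-yl}but-2-en-1-yl]-5-[(1E)-2-methylbuta-1,3-dien-1-yl]oxolan-2-one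
Product: 24 macrocyclic triene lactone (14-membered ring closed at C5=C6; 3E,5E,12Z; C7 OTBS; C8–C11 peroxide bridge; C15 is CH2; stereocentres as in 30)
Conditions: RuCl2(=CHPh)(H2IMes)(PCy3) (second-generation Grubbs catalyst, 10 mol%), toluene, 1 mM, 70 °C
Reagents that add atoms: none
Why: Ring-closing metathesis of the diene–ene type between the terminal alkene of the 1,3-diene and the C6 vinyl group with loss of ethene; the trisubstituted alkenes react far more slowly, and ruthenium alkylidenes tolerate dialkyl peroxides. No stereocentre is formed, and the geometry of the new alkene does not matter.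

Step 18
Reactants: 24 macrocyclic triene lactone
Product: 25 macrocyclic diene lactone (C5–C6 saturated; 3E,12Z; C7 OTBS; C8–C11 peroxide bridge; C15 is CH2)
Conditions: KO2CN=NCO2K, AcOH, MeOH/CH2Cl2, 0 to 20 °C, portionwise
Reagents that add atoms: none
Why: Diimide reduction, a concerted syn transfer of H2 whose rate falls steeply with alkene substitution, so the 1,2-disubstituted C5=C6 bond of the diene is saturated before either trisubstituted alkene. Diimide does not cleave O–O bonds and is the usual reductant for unsaturated peroxides.

Step 19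
Reactants: 25 macrocyclic diene lactone
Product: 28 7-O-(tert-butyldimethylsilyl)-7-O-deacetyl target (α-methylene lactone), via Mannich base 26 (not isolated), via methiodide 27 (not isolated)
Conditions: LiN(SiMe3)2, THF, −78 °C; CH2=NMe2+ I−, −78 to 0 °C; then MeI, MeOH, 20 °C; then aq NaHCO3, CH2Cl2, 20 °C
Reagents that add atoms: N,N-dimethylmethyleneiminium iodide (Eschenmoser's salt), C=[N+](C)C.[I-]; iodomethane, CI (its methyl group is carried only in 27)
Why: Lactone α-methylenation by enolate aminomethylation, N-methylation and E1cB loss of trimethylamine; the lactone CH2 is the only site acidic enough for the silylamide at −78 °C, and the new C15 centre is destroyed in the elimination.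

Step 20
Reactants: 28 7-O-(tert-butyldimethylsilyl)-7-O-deacetyl target
Product: 29 7-O-deacetyl target (free C7 alcohol)
Conditions: HF·pyridine, pyridine, THF, 0 to 20 °C
Reagents that add atoms: none
Why: Desilylation with buffered hydrogen fluoride, which avoids the basic fluoride sources that could add to the methylene lactone or abstract the C11 hydrogen.

Step 21
Reactants: 29 7-O-deacetyl target
Product: 30 (1S,2R,3E,7S,8R,11S,12Z)-7-acetoxy-8,11-epidioxycembra-3,12,15(17)-trien-16,2-olide
Conditions: Ac2O, pyridine, DMAP (0.1 equiv), CH2Cl2, 0 to 20 °C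
Reagents that add atoms: acetic anhydride, CC(=O)OC(C)=O
Why: DMAP-catalysed acylation of a hindered secondary alcohol; no stereocentre is touched.

## Compound list

1 | m-xylene | Cc1cccc(C)c1 | starting material
2 | 1,5-dimethylcyclohexa-1,4-diene | CC1=CCC=C(C)C1 | intermediate
3 | 1,3-dimethylcyclohexa-1,3-diene | CC1=CC(C)=CCC1 | intermediate
4 | dioxygen | O=O | starting material
5 | rac-(1R,4S)-1,5-dimethyl-2,3-dioxabicyclo[2.2.2]oct-5-ene (racemate) | C1=C(C)[C@H]2OO[C@]1(C)CC2 | intermediate
6 | secondary ozonide of 5 (1,2,4-trioxolane across C7 and C12; racemate, trioxolane carbons as formed) | CC12OOC(O1)[C@@]1(C)CC[C@@H]2OO1 | intermediate (not isolated)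
7 | rac-(3R,6S)-6-acetyl-3-methyl-1,2-dioxane-3-carbaldehyde (racemate) | O=C[C@@]1(C)CC[C@H](OO1)C(C)=O | intermediate
8 | rac-1-[(3S,6R)-6-[(1S)-1-hydroxyprop-2-en-1-yl]-6-methyl-1,2-dioxan-3-yl]ethan-1-one (racemate) | C=C[C@H](O)[C@@]1(C)CC[C@H](OO1)C(C)=O | intermediate
9 | 1-[(3S,6R)-6-[(1S)-1-hydroxyprop-2-en-1-yl]-6-methyl-1,2-dioxan-3-yl]ethan-1-one (single enantiomer) | C=C[C@H](O)[C@@]1(C)CC[C@H](OO1)C(C)=O | intermediate
10 | 1-[(3S,6R)-6-[(1S)-1-(tert-butyldimethylsilyloxy)prop-2-en-1-yl]-6-methyl-1,2-dioxan-3-yl]ethan-1-one | C=C[C@H](O[Si](C)(C)C(C)(C)C)[C@@]1(C)CC[C@H](OO1)C(C)=O | intermediate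
11 | (S)-5-(hydroxymethyl)furan-2(5H)-one | O=C1C=C[C@@H](CO)O1 | starting material
12 | (S)-5-[(tert-butyldimethylsilyloxy)methyl]furan-2(5H)-one | O=C1C=C[C@@H](CO[Si](C)(C)C(C)(C)C)O1 | intermediate
13 | (4R,5S)-5-[(tert-butyldimethylsilyloxy)methyl]-4-ethenyloxolan-2-one | O=C1C[C@H](C=C)[C@@H](CO[Si](C)(C)C(C)(C)C)O1 | intermediate
14 | B-alkyl-9-BBN adduct of 13 (boron on the terminal carbon, C13) | O=C1C[C@H](CCB2C3CCCC2CCC3)[C@@H](CO[Si](C)(C)C(C)(C)C)O1 | intermediate (not isolated)
15 | (4S,5S)-5-[(tert-butyldimethylsilyloxy)methyl]-4-(2-hydroxyethyl)oxolan-2-one | O=C1C[C@H](CCO)[C@@H](CO[Si](C)(C)C(C)(C)C)O1 | intermediate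
16 | (4R,5S)-5-[(tert-butyldimethylsilyloxy)methyl]-4-(2-iodoethyl)oxolan-2-one | O=C1C[C@H](CCI)[C@@H](CO[Si](C)(C)C(C)(C)C)O1 | intermediate
17 | (4R,5S)-5-(hydroxymethyl)-4-(2-iodoethyl)oxolan-2-one | O=C1C[C@H](CCI)[C@@H](CO)O1 | intermediate
18 | (2S,3R)-3-(2-iodoethyl)-5-oxooxolane-2-carbaldehyde | O=C1C[C@H](CCI)[C@@H](C=O)O1 | intermediate (not isolated)
19 | (2E)-3-[(2S,3R)-3-(2-iodoethyl)-5-oxooxolan-2-yl]-2-methylprop-2-enal | O=C1C[C@H](CCI)[C@@H](/C=C(\C)C=O)O1 | intermediate
20 | (4R,5S)-4-(2-iodoethyl)-5-[(1E)-2-methylbuta-1,3-dien-1-yl]oxolan-2-one | O=C1C[C@H](CCI)[C@@H](/C=C(\C)C=C)O1 | intermediate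
21 | {2-[(2S,3R)-2-[(1E)-2-methylbuta-1,3-dien-1-yl]-5-oxooxolan-3-yl]ethyl}triphenylphosphonium iodide | O=C1C[C@H](CC[P+](c2ccccc2)(c2ccccc2)c2ccccc2)[C@@H](/C=C(\C)C=C)O1.[I-] | intermediate
22 | ylide of 21 (P=C13) | O=C1C[C@H](CC=P(c2ccccc2)(c2ccccc2)c2ccccc2)[C@@H](/C=C(\C)C=C)O1 | intermediate (not isolated)
23 | (4S,5S)-4-[(2Z)-3-{(3S,6R)-6-[(1S)-1-(tert-butyldimethylsilyloxy)prop-2-en-1-yl]-6-methyl-1,2-dioxan-3-yl}but-2-en-1-yl]-5-[(1E)-2-methylbuta-1,3-dien-1-yl]oxolan-2-one | C=C[C@H](O[Si](C)(C)C(C)(C)C)[C@@]1(C)CC[C@H](OO1)/C(C)=C\C[C@H]1CC(=O)O[C@@H]1/C=C(\C)C=C | intermediate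
24 | macrocyclic triene lactone: 7-O-TBS-8,11-epidioxy-17-norcembra-3E,5E,12Z-trien-16,2-olide, stereocentres as in 30 | O=C1O[C@@H]2/C=C(\C)/C=C/[C@H](O[Si](C)(C)C(C)(C)C)[C@@]3(C)CC[C@H](OO3)/C(C)=C\C[C@H]2C1 | intermediate
25 | macrocyclic diene lactone: 7-O-TBS-8,11-epidioxy-17-norcembra-3E,12Z-dien-16,2-olide | O=C1O[C@@H]2/C=C(\C)CC[C@H](O[Si](C)(C)C(C)(C)C)[C@@]3(C)CC[C@H](OO3)/C(C)=C\C[C@H]2C1 | intermediate
26 | Mannich base: 25 with CH2NMe2 on C15, trans to the C14 arm | O=C1O[C@@H]2/C=C(\C)CC[C@H](O[Si](C)(C)C(C)(C)C)[C@@]3(C)CC[C@H](OO3)/C(C)=C\C[C@H]2[C@@H]1CN(C)C | intermediate (not isolated)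
27 | methiodide of 26 (trimethylammonium iodide) | O=C1O[C@@H]2/C=C(\C)CC[C@H](O[Si](C)(C)C(C)(C)C)[C@@]3(C)CC[C@H](OO3)/C(C)=C\C[C@H]2[C@@H]1C[N+](C)(C)C.[I-] | intermediate (not isolated)
28 | 7-O-(tert-butyldimethylsilyl)-7-O-deacetyl target | C=C1C(=O)O[C@@H]2/C=C(\C)CC[C@H](O[Si](C)(C)C(C)(C)C)[C@@]3(C)CC[C@H](OO3)/C(C)=C\C[C@@H]12 | intermediate
29 | 7-O-deacetyl target (free C7 alcohol) | C=C1C(=O)O[C@@H]2/C=C(\C)CC[C@H](O)[C@@]3(C)CC[C@H](OO3)/C(C)=C\C[C@@H]12 | intermediate
30 | (1S,2R,3E,7S,8R,11S,12Z)-7-acetoxy-8,11-epidioxycembra-3,12,15(17)-trien-16,2-olide | C=C1C(=O)O[C@@H]2/C=C(\C)CC[C@H](OC(C)=O)[C@@]3(C)CC[C@H](OO3)/C(C)=C\C[C@@H]12 | target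

## Step count and weak points

Total: 21 steps. Longest linear sequence: 14 steps (11 to 30 through steps 8–21); the branch from m-xylene is 13 steps (steps 1–7 and 16–21).

**Step 3 (key step).** Ene hydroperoxidation at the allylic methyl and ring positions may compete with cycloaddition, and the regioisomeric dienes carried from step 2 are photooxygenated as well; both lower the share of the wanted bicycle, which is also volatile and base-sensitive during isolation. Fallback: oxygenate 3 with ground-state dioxygen under radical-cation catalysis ((4-BrC6H4)3N·+ SbCl6−, CH2Cl2, −78 °C), a chain process in which the diene radical cation captures O2 and which has no ene channel. It sets out from 3 and returns at 5 and makes no new compound.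

**Step 5.** Facial selectivity may be poor because the methyl group and the ring CH2 on C8 differ little in size, and any chelation through the peroxide oxygen would reverse the sense; attack at the ketone or base-triggered O–O cleavage at C11 would cost material. Fallback: replace substrate control by catalyst control. Zn(CH=CH2)2 with (2S)-(−)-3-exo-(dimethylamino)isoborneol delivers vinyl to the Si face of the aldehyde of both enantiomers of 7, so the 7S centre is set by the ligand. The 8R,11S series gives 9 directly, and the 8S,11R series gives the diastereomeric alcohol 1-[(3R,6S)-6-[(1S)-1-hydroxyprop-2-en-1-yl]-6-methyl-1,2-dioxan-3-yl]ethan-1-one F1, which is removed by chromatography. This sets out from 7, returns at 9 and replaces step 6.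

**Step 6.** Epoxidation of the fast enantiomer may be slow or poorly selective because the carbinol is flanked by a quaternary carbon. Fallback: enzymatic acylation with Candida antarctica lipase B and vinyl acetate in hexane, which esterifies the 7R enantiomer to (1R)-1-[(3S,6R)-6-acetyl-3-methyl-1,2-dioxan-3-yl]prop-2-en-1-yl acetate F2 and leaves the 7S alcohol. It sets out from 8 and returns at 9.

**Step 16.** The basic ylide may abstract the C11 hydrogen of 10 with cleavage of the O–O bond, it may be quenched or acylated by its own lactone, and the Z selectivity may erode for a ring-bound peroxy carbon. Fallback: mask the lactone before the coupling. From 20, i-Bu2AlH (toluene, −78 °C) gives the lactol (4R,5S)-4-(2-iodoethyl)-5-[(1E)-2-methylbuta-1,3-dien-1-yl]oxolan-2-ol F3, and MeOH with pyridinium tosylate gives the methyl acetal (2S,3R)-3-(2-iodoethyl)-5-methoxy-2-[(1E)-2-methylbuta-1,3-dien-1-yl]oxolane F4. PPh3 gives the phosphonium iodide of the methyl acetal F5, whose ylide is coupled with 10 to the acetal analogue of 23 F6. Pyridinium tosylate in wet acetone releases the lactol analogue of 23 F7, and Dess–Martin periodinane oxidises it to the lactone. This sets out from 20 and returns at 23.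

**Step 17.** Closure may be slow at the vinyl group next to the silyloxy-bearing C7 and the quaternary C8, which would let oligomerisation, attack at the internal alkene of the diene or slow ruthenium-induced decay of the peroxide take over. Fallback: metathesise the free allylic alcohol, a substrate class in which the hydroxyl assists the catalyst. HF·pyridine converts 23 into the seco allylic alcohol F8, the same ruthenium catalyst closes it to the macrocyclic dienol F9, diimide saturates C5=C6 to give the macrocyclic alcohol F10, and TBSOTf with 2,6-lutidine restores the silyl ether. This sets out from 23 and returns at 25.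

Further compounds
F0 | step 3 | none | none
F1 | step 5 | 1-[(3R,6S)-6-[(1S)-1-hydroxyprop-2-en-1-yl]-6-methyl-1,2-dioxan-3-yl]ethan-1-one | C=C[C@H](O)[C@]1(C)CC[C@@H](OO1)C(C)=O
F2 | step 6 | (1R)-1-[(3S,6R)-6-acetyl-3-methyl-1,2-dioxan-3-yl]prop-2-en-1-yl acetate | C=C[C@@H](OC(C)=O)[C@]1(C)CC[C@@H](OO1)C(C)=O
F3 | step 16 | (4R,5S)-4-(2-iodoethyl)-5-[(1E)-2-methylbuta-1,3-dien-1-yl]oxolan-2-ol (anomer mixture) | OC1C[C@H](CCI)[C@@H](/C=C(\C)C=C)O1
F4 | step 16 | (2S,3R)-3-(2-iodoethyl)-5-methoxy-2-[(1E)-2-methylbuta-1,3-dien-1-yl]oxolane (anomer mixture) | COC1C[C@H](CCI)[C@@H](/C=C(\C)C=C)O1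
F5 | step 16 | {2-[(2S,3R)-5-methoxy-2-[(1E)-2-methylbuta-1,3-dien-1-yl]oxolan-3-yl]ethyl}triphenylphosphonium iodide | COC1C[C@H](CC[P+](c2ccccc2)(c2ccccc2)c2ccccc2)[C@@H](/C=C(\C)C=C)O1.[I-]
F6 | step 16 | acetal analogue of 23 (C16 as methyl lactol ether) | C=C[C@H](O[Si](C)(C)C(C)(C)C)[C@@]1(C)CC[C@H](OO1)/C(C)=C\C[C@H]1CC(OC)O[C@@H]1/C=C(\C)C=C
F7 | step 16 | lactol analogue of 23 (C16 as hemiacetal) | C=C[C@H](O[Si](C)(C)C(C)(C)C)[C@@]1(C)CC[C@H](OO1)/C(C)=C\C[C@H]1CC(O)O[C@@H]1/C=C(\C)C=C
F8 | step 17 | seco allylic alcohol (23 without the silyl group) | C=C[C@H](O)[C@@]1(C)CC[C@H](OO1)/C(C)=C\C[C@H]1CC(=O)O[C@@H]1/C=C(\C)C=C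
F9 | step 17 | macrocyclic dienol (24 without the silyl group) | O=C1O[C@@H]2/C=C(\C)/C=C/[C@H](O)[C@@]3(C)CC[C@H](OO3)/C(C)=C\C[C@H]2C1
F10 | step 17 | macrocyclic alcohol (25 without the silyl group) | O=C1O[C@@H]2/C=C(\C)CC[C@H](O)[C@@]3(C)CC[C@H](OO3)/C(C)=C\C[C@H]2C1
A1 | alternative 1 | 14-membered C2 allylic alcohol (C11 ketone, E C7=C8, silyl-protected C17 alcohol) | C=C(CO[Si](C)(C)C(C)(C)C)[C@@H]1C/C=C(C)\C(=O)CC/C(C)=C/CC/C(C)=C/[C@H]1O
A2 | alternative 1 | seco aldehyde with E-alkenyl iodide at C3 | C=C(CO[Si](C)(C)C(C)(C)C)[C@@H](C=O)C/C=C(C)\C(=O)CC/C(C)=C/CC/C(C)=C/I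
A3 | alternative 2 | 7-O-deacetyl target (identical with 29) | C=C1C(=O)O[C@@H]2/C=C(\C)CC[C@H](O)[C@@]3(C)CC[C@H](OO3)/C(C)=C\C[C@@H]12
A4 | alternative 2 | macrocyclic C8 hydroperoxide with C11 ketone | C=C1C(=O)O[C@@H]2/C=C(\C)CC[C@H](O)[C@](C)(OO)CCC(=O)/C(C)=C\C[C@@H]12
A5 | alternative 3 | macrocyclic trienone lactone (C11 ketone, E C7=C8) | C=C1C(=O)O[C@@H]2/C=C(\C)CC/C=C(\C)CCC(=O)/C(C)=C\C[C@@H]12
A6 | alternative 3 | 14-membered β-keto lactone (C7 allylic ester, isopropenyl on C7) | C=C1C(=O)O[C@@H]2/C=C(\C)CCC(C(C)=C)OC(=O)CC(=O)/C(C)=C\C[C@@H]12
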